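**Plan**

- Retrosynthetic cuts, in order: the two ester C–O bonds; the C3–O and C4–O bonds (back to a C3=C4 alkene); the C7–C8 bond of ring B; the C4–CH3 bond (back to a C4 ketone); and last, in a single operation, the C10–CH3 and C5–C6 bonds.
- Enabling feature: C4 can be a carbonyl carbon, and then C5 (ring-fusion CH) and C10 (quaternary, angular methyl) are its α- and β-carbons inside ring A (C1–C5, C10). Ring A is therefore a 3-substituted cyclohexenone that takes the angular methyl at C10 by conjugate addition and the C6–C7–C11 arm of ring B at C5 by alkylation of the enolate so formed.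
- Forward order: ring A comes from the benzene ring of 2-(3-methoxyphenyl)ethanol (Birch reduction); three components are joined on it; ring B (C5–C10) closes afterwards by an intramolecular carbonyl-ene reaction between C8 and C7; the C3/C4 oxygens and the two esters come last.
- Stereochemistry: C10 from the chiral copper–phosphoramidite catalyst; C5 relayed from C10 in the alkylation; C4 and C3 from α-face osmylation opposite the axial C10 methyl, C3 then being inverted by oxidation and hydroxyl-directed reduction.

Key step: step 3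

Remark: eudesmane numbering is used throughout. Which antipode of the phosphoramidite sends methyl to the Si face of the enone β-carbon is to be confirmed in a first run; the other antipode is used if needed.

**Route**

Step 1
Reactants: 1 2-(3-methoxyphenyl)ethan-1-ol
Product: 4 3-(2-hydroxyethyl)cyclohex-2-en-1-one, via Birch diene 2 (not isolated), via unconjugated enone 3 (not isolated)
Conditions: Li, NH3 (l), t-BuOH, THF, −78 to −33 °C; NH4Cl; NH3 evaporated; then 2 M HCl, THF, rt
Reagents that add atoms: water, O
Why: Birch reduction of the anisole gives the 2,5-dihydro enol ether, and aqueous acid hydrolyses it to the ketone and moves the double bond into conjugation, a standard entry to 3-substituted cyclohexenones that creates no stereocentre.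

Step 2
Reactants: 4 3-(2-hydroxyethyl)cyclohex-2-en-1-one
Product: 5 3-[2-(tert-butyldimethylsilyloxy)ethyl]cyclohex-2-en-1-one
Conditions: TBSCl, imidazole, DMF, 0 °C to rt
Reagents that add atoms: tert-butyldimethylsilyl chloride, CC(C)(C)[Si](C)(C)Cl
Why: Imidazole-promoted silylation of a primary alcohol, which masks the hydroxyl against AlMe3, MeLi and the amide base used later.

Step 3
Reactants: 5 3-[2-(tert-butyldimethylsilyloxy)ethyl]cyclohex-2-en-1-one; 6 trimethylaluminium; 7 prenyl bromide
Product: 10 (2R,3R)-3-[2-(tert-butyldimethylsilyloxy)ethyl]-3-methyl-2-(3-methylbut-2-en-1-yl)cyclohexan-1-one, via dimethylaluminium enolate 8 (not isolated), via lithium aluminate enolate 9 (not isolated)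
Conditions: [Cu(MeCN)4]BF4 (5 mol %), O,O′-(2,2′-biphenyldiyl) N,N-bis[1-(2-naphthyl)ethyl]phosphoramidite (single antipode, 10 mol %), 6 (1.4 equiv), Et2O, −30 °C; then THF, MeLi (1.4 equiv), −30 to 0 °C; then 7 (3 equiv), DMPU, −40 °C to rt; aq NH4Cl
Reagents that add atoms: none
Why: A monovalent copper–phosphoramidite complex takes a methyl group from AlMe3, binds the enone that aluminium activates at oxygen and passes through a trivalent copper σ-alkyl species whose reductive elimination forms the C10–CH3 bond and leaves the aluminium enolate 8 with its double bond fixed between C4 and C5; MeLi then converts this weakly nucleophilic enolate into the aluminate 9, which displaces bromide from the primary carbon of prenyl bromide to form the C5–C6 bond. The closest known reaction type is the copper-catalysed asymmetric conjugate addition of trialkylaluminium reagents to 3-substituted cyclohexenones with trapping of the enolate by an allylic halide. No ring is closed. C10 is set by the ligand (methyl to the Si face of the β-carbon), and C5 by the substrate: the electrophile adds axially to the half-chair enolate on the face away from the pseudo-axial silyloxyethyl arm, that is cis to the new methyl group, the arrangement that later becomes the trans ring fusion. The step needs 1,4- over 1,2-addition (secured by copper catalysis at low temperature), alkylation at C5 and not at C3 (secured by the regiodefined enolate, which the aluminate keeps from equilibrating) and attack at the CH2 end of the allyl unit (secured by the unhindered primary bromide).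

Step 4
Reactants: 10 (2R,3R)-3-[2-(tert-butyldimethylsilyloxy)ethyl]-3-methyl-2-(3-methylbut-2-en-1-yl)cyclohexan-1-one
Product: 12 (5R,6R)-5-[2-(tert-butyldimethylsilyloxy)ethyl]-5-methyl-6-(3-methylbut-2-en-1-yl)cyclohex-1-en-1-yl trifluoromethanesulfonate, via potassium enolate 11 (not isolated)
Conditions: KN(SiMe3)2, THF, −78 °C; then PhNTf2, −78 to 0 °C
Reagents that add atoms: N-phenylbis(trifluoromethanesulfonimide), O=S(=O)(N(c1ccccc1)S(=O)(=O)C(F)(F)F)C(F)(F)F
Why: Kinetic deprotonation by the hindered amide base removes a proton from the C3 methylene and not from the congested C5 methine, and O-sulfonylation of this enolate gives the Δ3 enol triflate without touching the C5 stereocentre (regioselective enol triflate formation).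

Step 5
Reactants: 12 (5R,6R)-5-[2-(tert-butyldimethylsilyloxy)ethyl]-5-methyl-6-(3-methylbut-2-en-1-yl)cyclohex-1-en-1-yl trifluoromethanesulfonate
Product: 13 tert-butyl{2-[(1R,2R)-1,3-dimethyl-2-(3-methylbut-2-en-1-yl)cyclohex-3-en-1-yl]ethoxy}dimethylsilane
Conditions: MeMgBr, Fe(acac)3 (5 mol %), THF/NMP, −30 to 0 °C
Reagents that add atoms: methylmagnesium bromide, C[Mg]Br
Why: Iron-catalysed Kumada-type cross-coupling of the alkenyl triflate with the methyl Grignard reagent replaces the triflate by the C4 methyl group with the double bond held at C3=C4, the silyl ether and the prenyl alkene being inert.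

Step 6
Reactants: 13 tert-butyl{2-[(1R,2R)-1,3-dimethyl-2-(3-methylbut-2-en-1-yl)cyclohex-3-en-1-yl]ethoxy}dimethylsilane
Product: 14 2-[(1R,2R)-1,3-dimethyl-2-(3-methylbut-2-en-1-yl)cyclohex-3-en-1-yl]ethan-1-ol
Conditions: Bu4NF, THF, 0 °C to rt
Reagents that add atoms: none
Why: Fluoride-induced cleavage of the silyl ether, driven by the strength of the Si–F bond, frees the primary alcohol while both alkenes are unaffected.

Step 7
Reactants: 14 2-[(1R,2R)-1,3-dimethyl-2-(3-methylbut-2-en-1-yl)cyclohex-3-en-1-yl]ethan-1-ol
Product: 15 2-[(1R,2R)-1,3-dimethyl-2-(3-methylbut-2-en-1-yl)cyclohex-3-en-1-yl]acetaldehyde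
Conditions: Dess–Martin periodinane (DMP), pyridine, CH2Cl2, 0 °C to rt
Reagents that add atoms: none
Why: Dess–Martin oxidation converts the primary alcohol into the C8 aldehyde under buffered conditions that neither isomerise the alkenes nor start the cyclisation early.

Step 8
Reactants: 15 2-[(1R,2R)-1,3-dimethyl-2-(3-methylbut-2-en-1-yl)cyclohex-3-en-1-yl]acetaldehyde
Product: 16 (5R,7R,8S,10R)-eudesma-3,11-dien-8-ol
Conditions: Me2AlCl (1.3 equiv), CH2Cl2, −78 to −20 °C
Reagents that add atoms: none
Why: Lewis-acid-promoted intramolecular carbonyl-ene reaction of the citronellal-to-isopulegol type, in which the aldehyde activated by Me2AlCl is attacked by C7 of the prenyl alkene through a six-membered chair while a methyl hydrogen passes to oxygen, so that ring B closes as a trans-decalin with the hydroxyl and isopropenyl groups expected to be equatorial, both new centres being removed in step 9.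

Step 9
Reactants: 16 (5R,7R,8S,10R)-eudesma-3,11-dien-8-ol
Product: 18 (5R,10R)-eudesma-3,7(11)-dien-8-one, via isopropenyl ketone 17 (not isolated)
Conditions: DMP, pyridine, CH2Cl2, rt; filtration through silica; then NaOMe (cat), MeOH, rt
Reagents that add atoms: none
Why: Dess–Martin oxidation gives the β,γ-unsaturated ketone, and methoxide moves the double bond through the dienolate into conjugation to give the more stable α-isopropylidene ketone (the isopulegone-to-pulegone isomerisation), which erases the C7 and C8 stereocentres.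

Step 10
Reactants: 18 (5R,10R)-eudesma-3,7(11)-dien-8-one
Product: 19 (3R,4S,5R,10R)-3,4-dihydroxyeudesm-7(11)-en-8-one
Conditions: OsO4 (2.5 mol %), N-methylmorpholine N-oxide, acetone/H2O, rt
Reagents that add atoms: osmium tetroxide, O=[Os](=O)(=O)=O; N-methylmorpholine N-oxide, C[N+]1([O-])CCOCC1; water, O
Why: Catalytic syn-dihydroxylation with OsO4 (Upjohn conditions) selects the electron-rich trisubstituted ring A alkene over the electron-poor tetrasubstituted enone double bond and approaches from the α face, away from the axial C10 methyl group, so that C3 and C4 both receive α oxygen.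

Step 11
Reactants: 19 (3R,4S,5R,10R)-3,4-dihydroxyeudesm-7(11)-en-8-one
Product: 20 (4S,5R,10R)-4-hydroxyeudesm-7(11)-ene-3,8-dione
Conditions: IBX, DMSO, rt
Reagents that add atoms: none
Why: IBX oxidises the secondary C3 hydroxyl of the 1,2-diol to the ketone without cleaving the C3–C4 bond and cannot oxidise the tertiary C4 hydroxyl.

Step 12
Reactants: 20 (4S,5R,10R)-4-hydroxyeudesm-7(11)-ene-3,8-dione
Product: 21 (3S,4S,5R,10R)-3,4-dihydroxyeudesm-7(11)-en-8-one
Conditions: Me4NBH(OAc)3, MeCN/AcOH (1:1), −20 to 0 °C
Reagents that add atoms: none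
Why: Hydroxyl-directed triacetoxyborohydride reduction, in which the C4 hydroxyl exchanges onto boron and hydride is delivered within the complex to the α face of the C3 carbonyl, also the face away from the axial C4 methyl group, giving the equatorial 3β alcohol while the conjugated C8 ketone, which has no directing hydroxyl, is left alone.

Step 13
Reactants: 21 (3S,4S,5R,10R)-3,4-dihydroxyeudesm-7(11)-en-8-one; 22 angelic acid
Product: 23 (3S,4S,5R,10R)-4-hydroxy-8-oxoeudesm-7(11)-en-3-yl (Z)-2-methylbut-2-enoate
Conditions: 22, 2,4,6-trichlorobenzoyl chloride, Et3N, toluene, rt; then 21, 75 °C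
Reagents that add atoms: none
Why: Yamaguchi esterification, in which the mixed anhydride of angelic acid is attacked at the less hindered angeloyl carbonyl by the secondary C3 hydroxyl, the tertiary C4 hydroxyl being too hindered to react and the absence of a nucleophilic catalyst guarding against Z-to-E isomerisation to the tiglate.

Step 14
Reactants: 23 (3S,4S,5R,10R)-4-hydroxy-8-oxoeudesm-7(11)-en-3-yl (Z)-2-methylbut-2-enoate
Product: 24 (3S,4S,5R,10R)-4-acetoxy-8-oxoeudesm-7(11)-en-3-yl (Z)-2-methylbut-2-enoate (CNP0141494.1)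
Conditions: Ac2O, Sc(OTf)3 (5 mol %), MeCN, −20 to 0 °C
Reagents that add atoms: acetic anhydride, CC(=O)OC(C)=O
Why: Lewis-acid-catalysed acylation with Sc(OTf)3 and acetic anhydride acetylates hindered tertiary alcohols at low temperature, the adjacent acyloxy group disfavouring ionisation at C4, which completes the target.

**Compound list**

1 | 2-(3-methoxyphenyl)ethan-1-ol | COc1cccc(CCO)c1 | starting material
2 | 2-(5-methoxycyclohexa-1,4-dien-1-yl)ethan-1-ol | COC1=CCC=C(CCO)C1 | intermediate
3 | 3-(2-hydroxyethyl)cyclohex-3-en-1-one | O=C1CC(CCO)=CCC1 | intermediate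
4 | 3-(2-hydroxyethyl)cyclohex-2-en-1-one | O=C1C=C(CCO)CCC1 | intermediate
5 | 3-[2-(tert-butyldimethylsilyloxy)ethyl]cyclohex-2-en-1-one | O=C1C=C(CCO[Si](C)(C)C(C)(C)C)CCC1 | intermediate
6 | trimethylaluminium | C[Al](C)C | starting material
7 | prenyl bromide (1-bromo-3-methylbut-2-ene) | CC(C)=CCBr | starting material
8 | dimethylaluminium (R)-3-[2-(tert-butyldimethylsilyloxy)ethyl]-3-methylcyclohex-1-en-1-olate | C[Al](C)OC1=C[C@@](C)(CCO[Si](C)(C)C(C)(C)C)CCC1 | intermediate
9 | lithium trimethyl{[(R)-3-[2-(tert-butyldimethylsilyloxy)ethyl]-3-methylcyclohex-1-en-1-yl]oxy}aluminate | [Li+].C[Al-](C)(C)OC1=C[C@@](C)(CCO[Si](C)(C)C(C)(C)C)CCC1 | intermediate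
10 | (2R,3R)-3-[2-(tert-butyldimethylsilyloxy)ethyl]-3-methyl-2-(3-methylbut-2-en-1-yl)cyclohexan-1-one (methyl and prenyl cis) | O=C1CCC[C@](C)(CCO[Si](C)(C)C(C)(C)C)[C@H]1CC=C(C)C | intermediate
11 | potassium (5R,6R)-5-[2-(tert-butyldimethylsilyloxy)ethyl]-5-methyl-6-(3-methylbut-2-en-1-yl)cyclohex-1-en-1-olate | [K+].[O-]C1=CCC[C@](C)(CCO[Si](C)(C)C(C)(C)C)[C@H]1CC=C(C)C | intermediate
12 | (5R,6R)-5-[2-(tert-butyldimethylsilyloxy)ethyl]-5-methyl-6-(3-methylbut-2-en-1-yl)cyclohex-1-en-1-yl trifluoromethanesulfonate | O=S(=O)(OC1=CCC[C@](C)(CCO[Si](C)(C)C(C)(C)C)[C@H]1CC=C(C)C)C(F)(F)F | intermediate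
13 | tert-butyl{2-[(1R,2R)-1,3-dimethyl-2-(3-methylbut-2-en-1-yl)cyclohex-3-en-1-yl]ethoxy}dimethylsilane | CC1=CCC[C@](C)(CCO[Si](C)(C)C(C)(C)C)[C@H]1CC=C(C)C | intermediate
14 | 2-[(1R,2R)-1,3-dimethyl-2-(3-methylbut-2-en-1-yl)cyclohex-3-en-1-yl]ethan-1-ol | CC1=CCC[C@](C)(CCO)[C@H]1CC=C(C)C | intermediate
15 | 2-[(1R,2R)-1,3-dimethyl-2-(3-methylbut-2-en-1-yl)cyclohex-3-en-1-yl]acetaldehyde | CC1=CCC[C@](C)(CC=O)[C@H]1CC=C(C)C | intermediate
16 | (5R,7R,8S,10R)-eudesma-3,11-dien-8-ol (8α-OH, 7β-isopropenyl, 5α-H, 10β-CH3) | CC1=CCC[C@]2(C)C[C@H](O)[C@@H](C(C)=C)C[C@H]21 | intermediate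
17 | (5R,7R,10R)-eudesma-3,11-dien-8-one | CC1=CCC[C@]2(C)CC(=O)[C@@H](C(C)=C)C[C@H]21 | intermediate
18 | (5R,10R)-eudesma-3,7(11)-dien-8-one | CC1=CCC[C@]2(C)CC(=O)C(=C(C)C)C[C@H]21 | intermediate
19 | (3R,4S,5R,10R)-3,4-dihydroxyeudesm-7(11)-en-8-one (3α,4α-diol) | O[C@@H]1CC[C@]2(C)CC(=O)C(=C(C)C)C[C@H]2[C@]1(C)O | intermediate
20 | (4S,5R,10R)-4-hydroxyeudesm-7(11)-ene-3,8-dione (4α-OH) | O=C1CC[C@]2(C)CC(=O)C(=C(C)C)C[C@H]2[C@]1(C)O | intermediate
21 | (3S,4S,5R,10R)-3,4-dihydroxyeudesm-7(11)-en-8-one (3β,4α-diol) | O[C@H]1CC[C@]2(C)CC(=O)C(=C(C)C)C[C@H]2[C@]1(C)O | intermediate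
22 | angelic acid ((Z)-2-methylbut-2-enoic acid) | C/C=C(/C)C(=O)O | starting material
23 | (3S,4S,5R,10R)-4-hydroxy-8-oxoeudesm-7(11)-en-3-yl (Z)-2-methylbut-2-enoate | C/C=C(/C)C(=O)O[C@H]1CC[C@]2(C)CC(=O)C(=C(C)C)C[C@H]2[C@]1(C)O | intermediate
24 | (3S,4S,5R,10R)-4-acetoxy-8-oxoeudesm-7(11)-en-3-yl (Z)-2-methylbut-2-enoate (3β-angeloyloxy, 4α-acetoxy, 5α-H, 10β-CH3) | C/C=C(/C)C(=O)O[C@H]1CC[C@]2(C)CC(=O)C(=C(C)C)C[C@H]2[C@]1(C)OC(C)=O | target

**Step count and risks**

Total: 14 steps. Longest linear sequence: 14 steps, from 1 to 24.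

The three steps most likely to fail:

Step 3. The aluminium enolate may alkylate sluggishly, which allows proton transfer and loss of regiochemistry. The larger concern is weak facial discrimination at C5: the methyl group and the silyloxyethyl arm on C10 differ little in size near the reacting carbon, so prenyl may also enter cis to the arm. The two C5 epimers of 10 differ only at an enolisable centre, so an unwanted epimer can in principle be separated, equilibrated with base and recycled. If that is not workable, the fallback replaces substrate control by catalyst control. It sets out from 5 and 6: the conjugate addition is run as in step 3, but the aluminium enolate 8 is acylated on oxygen with prenyl chloroformate to give 3-methylbut-2-en-1-yl (R)-3-[2-(tert-butyldimethylsilyloxy)ethyl]-3-methylcyclohex-1-en-1-yl carbonate F1, which is isolated. Treatment with Pd2(dba)3 and a chiral diphosphine of the bis(2-diphenylphosphinobenzamide) type (matched antipode) in toluene should then bring about decarboxylative allylic alkylation: zerovalent palladium ionises the carbonate, carbon dioxide is lost, and the enolate attacks the CH2 terminus of the palladium-bound prenyl unit with the ligand deciding the face at C5. The route is rejoined at 10.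

Step 8. The ring A trisubstituted alkene may compete for the activated aldehyde (Prins-type attack of C3 leading to a bridged skeleton) instead of the prenyl alkene closing ring B. The fallback performs the ring closure while ring A still carries the electron-poor enol triflate, which cannot act as a nucleophile. It sets out from 12: HF·pyridine in THF should give (5R,6R)-5-(2-hydroxyethyl)-5-methyl-6-(3-methylbut-2-en-1-yl)cyclohex-1-en-1-yl trifluoromethanesulfonate F2. Dess–Martin oxidation should give (5R,6R)-5-methyl-6-(3-methylbut-2-en-1-yl)-5-(2-oxoethyl)cyclohex-1-en-1-yl trifluoromethanesulfonate F3. Me2AlCl should close ring B to (5R,7R,8S,10R)-8-hydroxy-7-isopropenyl-10-methyl-trans-octalin-4-yl trifluoromethanesulfonate (the C4 enol triflate of 15-noreudesma-3,11-dien-8α-ol) F4. Iron-catalysed coupling with excess MeMgBr and Fe(acac)3 then installs the C4 methyl group and rejoins the route at 16.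

Step 14. The hindered tertiary C4 hydroxyl may acylate incompletely, and forcing the conditions invites elimination at C4 or isomerisation of the angelate to the tiglate. The fallback places the acetate before the angelate. It sets out from 20: Ac2O, DMAP and Et3N in CH2Cl2 should acetylate the tertiary α-ketol to (4S,5R,10R)-3,8-dioxoeudesm-7(11)-en-4-yl acetate F5. NaBH4 in MeOH/CH2Cl2 at −78 °C should then reduce the saturated C3 ketone from the α face, in preference to the hindered conjugated C8 ketone, to give (3S,4S,5R,10R)-3-hydroxy-8-oxoeudesm-7(11)-en-4-yl acetate F6. This is kept cold and neutral to avoid acetyl migration to O3 and is esterified at once with 22 under the Yamaguchi conditions of step 13, which arrives at 24.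

**Further compounds**

F1 | step 3 | 3-methylbut-2-en-1-yl (R)-3-[2-(tert-butyldimethylsilyloxy)ethyl]-3-methylcyclohex-1-en-1-yl carbonate | CC(C)=CCOC(=O)OC1=C[C@@](C)(CCO[Si](C)(C)C(C)(C)C)CCC1
F2 | step 8 | (5R,6R)-5-(2-hydroxyethyl)-5-methyl-6-(3-methylbut-2-en-1-yl)cyclohex-1-en-1-yl trifluoromethanesulfonate | O=S(=O)(OC1=CCC[C@](C)(CCO)[C@H]1CC=C(C)C)C(F)(F)F
F3 | step 8 | (5R,6R)-5-methyl-6-(3-methylbut-2-en-1-yl)-5-(2-oxoethyl)cyclohex-1-en-1-yl trifluoromethanesulfonate | O=S(=O)(OC1=CCC[C@](C)(CC=O)[C@H]1CC=C(C)C)C(F)(F)F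
F4 | step 8 | (5R,7R,8S,10R)-8-hydroxy-7-isopropenyl-10-methyl-trans-octalin-4-yl trifluoromethanesulfonate (15-noreudesma-3,11-dien-8α-ol 4-triflate) | O=S(=O)(OC1=CCC[C@]2(C)C[C@H](O)[C@@H](C(C)=C)C[C@H]21)C(F)(F)F
F5 | step 14 | (4S,5R,10R)-3,8-dioxoeudesm-7(11)-en-4-yl acetate | O=C1CC[C@]2(C)CC(=O)C(=C(C)C)C[C@H]2[C@]1(C)OC(C)=O
F6 | step 14 | (3S,4S,5R,10R)-3-hydroxy-8-oxoeudesm-7(11)-en-4-yl acetate | O[C@H]1CC[C@]2(C)CC(=O)C(=C(C)C)C[C@H]2[C@]1(C)OC(C)=O
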